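**Assumption:** the target has no stereocentre (it is achiral), so no enantiocontrol is needed; the one stereocentre that appears on the route (the carbinol in 11) is made racemic and removed by oxidation in step 6.

**Retrosynthetic overview**
1. Target 15 comes from its 7-O-benzyl ether 14 by hydrogenolysis.
2. Ring C of 14 is closed last, by a new gold-catalysed demethylative 6-endo cycloisomerization of the mirror-symmetric 2,6-dimethoxyaryl ynone 12; this forms the O1–C2 bond and differentiates O1 from the 5-OMe.
3. Ynone 12 comes from aldehyde 8 and 4-ethynylanisole 9 (ring B, bought) by acetylide addition and oxidation.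
4. Aldehyde 8 comes from the symmetric pentaoxygenated arene 6 by ortho-lithiation and formylation at its only ring C–H.
5. Arene 6 (ring A) comes from syringol 1 by benzylation, double bromination and double Ullmann methoxylation; rings A and B are bought as arenes, ring C is formed last.

**Route**

Step 1
Reactants: 1 2,6-dimethoxyphenol (syringol)
Product: 2 2-(benzyloxy)-1,3-dimethoxybenzene
Conditions: BnBr (1.2 equiv), K2CO3 (2 equiv), DMF, 60 °C
Reagents that add atoms: benzyl bromide, BrCc1ccccc1
Why: Williamson ether synthesis (SN2 O-alkylation of the phenoxide) masks the future 7-OH as a benzyl ether that survives base, organolithiums and copper.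

Step 2
Reactants: 2 2-(benzyloxy)-1,3-dimethoxybenzene
Product: 4 3-(benzyloxy)-1,5-dibromo-2,4-dimethoxybenzene, via 2-(benzyloxy)-4-bromo-1,3-dimethoxybenzene 3 (not isolated)
Conditions: NBS (2.1 equiv), MeCN, 0 °C to rt, dark
Reagents that add atoms: N-bromosuccinimide, O=C1CCC(=O)N1Br
Why: Electrophilic aromatic bromination goes twice at the positions ortho/para to the two flanking methoxy groups, because the twisted central benzyloxy group is only a weak donor toward its para position.

Step 3
Reactants: 4 3-(benzyloxy)-1,5-dibromo-2,4-dimethoxybenzene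
Product: 6 3-(benzyloxy)-1,2,4,5-tetramethoxybenzene, via 3-(benzyloxy)-1-bromo-2,4,5-trimethoxybenzene 5 (not isolated)
Conditions: NaOMe (8 equiv), CuBr (20 mol %), MeOH/DMF, 110 °C
Reagents that add atoms: sodium methoxide, [Na+].[O-]C
Why: Copper-catalysed Ullmann-type methoxylation replaces both aryl bromides and gives the mirror-symmetric pentaoxygenated ring A with a single remaining ring C–H.

Step 4
Reactants: 6 3-(benzyloxy)-1,2,4,5-tetramethoxybenzene
Product: 8 4-(benzyloxy)-2,3,5,6-tetramethoxybenzaldehyde, via [4-(benzyloxy)-2,3,5,6-tetramethoxyphenyl]lithium 7 (not isolated)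
Conditions: n-BuLi (1.2 equiv), TMEDA, THF, 0 °C; then DMF, 0 °C to rt; then H2O
Reagents that add atoms: N,N-dimethylformamide, CN(C)C=O
Why: Directed ortho-metalation at the only ring C–H, which is flanked by two methoxy groups, followed by formylation of the aryllithium with DMF.

Step 5
Reactants: 8 4-(benzyloxy)-2,3,5,6-tetramethoxybenzaldehyde; 9 1-ethynyl-4-methoxybenzene (4-ethynylanisole)
Product: 11 racemic 1-[4-(benzyloxy)-2,3,5,6-tetramethoxyphenyl]-3-(4-methoxyphenyl)prop-2-yn-1-ol, via lithium (4-methoxyphenyl)acetylide 10 (not isolated)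
Conditions: 9, n-BuLi (1.1 equiv), THF, −78 °C; then 8, −78 to 0 °C; then H2O
Reagents that add atoms: none
Why: 1,2-Addition of a lithium acetylide to the aldehyde; the new carbinol centre is formed as a racemate, which does not matter because step 6 removes it.

Step 6
Reactants: 11 racemic 1-[4-(benzyloxy)-2,3,5,6-tetramethoxyphenyl]-3-(4-methoxyphenyl)prop-2-yn-1-ol
Product: 12 1-[4-(benzyloxy)-2,3,5,6-tetramethoxyphenyl]-3-(4-methoxyphenyl)prop-2-yn-1-one
Conditions: MnO2 (15 equiv), CH2Cl2, rt
Reagents that add atoms: none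
Why: MnO2 oxidation of a benzylic, propargylic alcohol is selective and leaves the ethers and the alkyne untouched.

Step 7
Reactants: 12 1-[4-(benzyloxy)-2,3,5,6-tetramethoxyphenyl]-3-(4-methoxyphenyl)prop-2-yn-1-one
Product: 14 7-(benzyloxy)-5,6,8-trimethoxy-2-(4-methoxyphenyl)-4H-chromen-4-one, via aurated methyloxonium triflimide 13 (not isolated)
Conditions: Ph3PAuNTf2 (5 mol %), (PhO)2P(O)OH (1.2 equiv), 4 Å MS, ClCH2CH2Cl, 60 °C
Reagents that add atoms: none
Why: Proposed new method: gold-catalysed demethylative 6-endo-dig cycloisomerization in which the cationic gold centre of Ph3PAuNTf2 π-activates the ynone, an ortho-methoxy oxygen (the two are equivalent by symmetry, and each is twisted out of plane and therefore ether-like) attacks the anisyl-stabilised β-carbon to give oxonium 13, diphenyl phosphate removes the O-methyl group by irreversible SN2 attack to form methyl diphenyl phosphate, and the phosphoric acid proton cleaves the C3–Au bond to release 14 and the catalyst, so that ring C is closed and O1 is differentiated from the 5-OMe under near-neutral conditions that spare the benzyl ether; the closest known reaction type is the iodine monochloride-induced demethylative cyclization of ortho-methoxyaryl ynones to 3-iodochromones, together with gold- and platinum-catalysed alkoxy-cyclizations of alkynes bearing aryl ethers.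

Step 8
Reactants: 14 7-(benzyloxy)-5,6,8-trimethoxy-2-(4-methoxyphenyl)-4H-chromen-4-one
Product: 15 7-hydroxy-5,6,8-trimethoxy-2-(4-methoxyphenyl)-4H-chromen-4-one (7-hydroxy-4',5,6,8-tetramethoxyflavone)
Conditions: H2 (1 atm), 10% Pd/C (palladium on carbon), EtOAc/MeOH, rt
Reagents that add atoms: none
Why: Catalytic hydrogenolysis cleaves only the benzyl ether, since the flavone C2=C3 bond, the carbonyl and the methyl ethers are inert at 1 atm and room temperature.

**Compound list**
1 | 2,6-dimethoxyphenol (syringol) | COc1cccc(OC)c1O | starting material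
2 | 2-(benzyloxy)-1,3-dimethoxybenzene | COc1cccc(OC)c1OCc1ccccc1 | intermediate
3 | 2-(benzyloxy)-4-bromo-1,3-dimethoxybenzene | COc1ccc(Br)c(OC)c1OCc1ccccc1 | intermediate
4 | 3-(benzyloxy)-1,5-dibromo-2,4-dimethoxybenzene | COc1c(Br)cc(Br)c(OC)c1OCc1ccccc1 | intermediate
5 | 3-(benzyloxy)-1-bromo-2,4,5-trimethoxybenzene | COc1cc(Br)c(OC)c(OCc2ccccc2)c1OC | intermediate
6 | 3-(benzyloxy)-1,2,4,5-tetramethoxybenzene | COc1cc(OC)c(OC)c(OCc2ccccc2)c1OC | intermediate
7 | [4-(benzyloxy)-2,3,5,6-tetramethoxyphenyl]lithium | [Li]c1c(OC)c(OC)c(OCc2ccccc2)c(OC)c1OC | intermediate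
8 | 4-(benzyloxy)-2,3,5,6-tetramethoxybenzaldehyde | O=Cc1c(OC)c(OC)c(OCc2ccccc2)c(OC)c1OC | intermediate
9 | 1-ethynyl-4-methoxybenzene (4-ethynylanisole) | C#Cc1ccc(OC)cc1 | starting material
10 | lithium (4-methoxyphenyl)acetylide | [Li]C#Cc1ccc(OC)cc1 | intermediate
11 | racemic 1-[4-(benzyloxy)-2,3,5,6-tetramethoxyphenyl]-3-(4-methoxyphenyl)prop-2-yn-1-ol | OC(C#Cc1ccc(OC)cc1)c1c(OC)c(OC)c(OCc2ccccc2)c(OC)c1OC | intermediate
12 | 1-[4-(benzyloxy)-2,3,5,6-tetramethoxyphenyl]-3-(4-methoxyphenyl)prop-2-yn-1-one | O=C(C#Cc1ccc(OC)cc1)c1c(OC)c(OC)c(OCc2ccccc2)c(OC)c1OC | intermediate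
13 | [7-(benzyloxy)-5,6,8-trimethoxy-2-(4-methoxyphenyl)-1-methyl-4-oxo-4H-chromen-1-ium-3-yl](triphenylphosphine)gold bis(trifluoromethanesulfonyl)imide (aurated methyloxonium triflimide) | C[O+]1C(c2ccc(OC)cc2)=C([Au-][P+](c2ccccc2)(c2ccccc2)c2ccccc2)C(=O)c2c(OC)c(OC)c(OCc3ccccc3)c(OC)c21.FC(F)(F)S(=O)(=O)[N-]S(=O)(=O)C(F)(F)F | intermediate
14 | 7-(benzyloxy)-5,6,8-trimethoxy-2-(4-methoxyphenyl)-4H-chromen-4-one | COc1ccc(-c2cc(=O)c3c(OC)c(OC)c(OCc4ccccc4)c(OC)c3o2)cc1 | intermediate
15 | 7-hydroxy-5,6,8-trimethoxy-2-(4-methoxyphenyl)-4H-chromen-4-one | COc1ccc(-c2cc(=O)c3c(OC)c(OC)c(O)c(OC)c3o2)cc1 | target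

**Summary**
Total step count: 8. Longest linear sequence: 8 steps (1 to 15); 4-ethynylanisole 9 is bought and enters at step 5.

**Steps most likely to fail, with fallbacks**

Step 7 (the proposed new reaction). It may fail through hydration of the ynone, enol phosphate formation or poor catalyst turnover. The fallback uses known chemistry and sets out from 12: treatment with ICl (1.5 equiv) in CH2Cl2 at −78 °C to rt effects the established iodocyclization, with loss of the ortho-methyl group as chloromethane, to give 7-(benzyloxy)-3-iodo-5,6,8-trimethoxy-2-(4-methoxyphenyl)-4H-chromen-4-one F1. Palladium-catalysed formate hydrodeiodination (Pd(OAc)2, PPh3, HCO2Na, DMF, 80 °C) then removes the iodine without touching the benzyl ether and comes back to the route at 14.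

Step 3 (double Ullmann methoxylation). Hydrodebromination or a stalled second substitution could lower the yield. The fallback sets out from 4 and builds the two C–O bonds by borylation and oxidation instead of C–O coupling: double Miyaura borylation (B2pin2, Pd(dppf)Cl2, KOAc, dioxane, 90 °C) gives 2,2'-[5-(benzyloxy)-4,6-dimethoxy-1,3-phenylene]bis(4,4,5,5-tetramethyl-1,3,2-dioxaborolane) F2. Oxidation (30% H2O2, THF/H2O, 0 °C to rt) gives 5-(benzyloxy)-4,6-dimethoxybenzene-1,3-diol F3, and O-methylation (MeI, K2CO3, acetone, reflux) comes back to the route at 6.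

Step 4 (ortho-lithiation and formylation). Competing benzylic deprotonation of the benzyl ether, followed by Wittig rearrangement, is the risk at 0 °C. The fallback sets out from 6 and replaces C–H deprotonation by halogen–metal exchange: NBS (1.05 equiv, MeCN, rt) brominates the only ring C–H to give 1-(benzyloxy)-4-bromo-2,3,5,6-tetramethoxybenzene F4. Bromine–lithium exchange (n-BuLi, THF, −78 °C), which is much faster than benzylic deprotonation at that temperature, followed by DMF and water, comes back to the route at 8.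

**Further compounds**
F1 | step 7 | 7-(benzyloxy)-3-iodo-5,6,8-trimethoxy-2-(4-methoxyphenyl)-4H-chromen-4-one | COc1ccc(-c2oc3c(OC)c(OCc4ccccc4)c(OC)c(OC)c3c(=O)c2I)cc1
F2 | step 3 | 2,2'-[5-(benzyloxy)-4,6-dimethoxy-1,3-phenylene]bis(4,4,5,5-tetramethyl-1,3,2-dioxaborolane) | COc1c(B2OC(C)(C)C(C)(C)O2)cc(B2OC(C)(C)C(C)(C)O2)c(OC)c1OCc1ccccc1
F3 | step 3 | 5-(benzyloxy)-4,6-dimethoxybenzene-1,3-diol | COc1c(O)cc(O)c(OC)c1OCc1ccccc1
F4 | step 4 | 1-(benzyloxy)-4-bromo-2,3,5,6-tetramethoxybenzene | COc1c(Br)c(OC)c(OC)c(OCc2ccccc2)c1OC
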